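West is read at 40 min and north at 10 min, while the dawn and dusk runs end at 5.00 min, and two chemists disagree over what those extra minutes do to the double product, the form that has taken up two partners on one substrate.

| flask | substrate | partner | capture agent | temperature | remark | time |
|---|---|---|---|---|---|---|
| dawn | 0.15 M | 0.57 M | 0.057 M | 20 °C | run made earlier |  |
| dusk | 0.36 M | 0.57 M | 0.057 M | 31 °C | run made earlier |  |
| north | 0.57 M | 0.570 M | 0.0570 M | 25 °C |  | 10 min |
| west | 0.20 M | 0.570 M | 0.0570 M | 25 °C |  | 40 min |

- dawn (time / min: double product / %, substrate / %): 0.417: 3.7, 70.0; 0.667: 5.5, 57.1; 1.00: 8.5, 41.1; 1.33: 14.3, 32.5; 2.00: 23.9, 20.5; 3.00: 34.4, 9.6; 5.00: 50.5, 4.2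
- dusk (time / min: double product / %, substrate / %): 0.250: 2.0, 63.2; 0.833: 16.7, 30.7; 1.33: 27.0, 20.2; 2.00: 33.8, 13.7; 3.00: 39.9, 10.3; 4.00: 45.1, 6.4; 5.00: 48.7, 5.9

(each reading ± 1 percentage point)

1. which of the two ends with the higher amount of double product, in percent of the substrate charged ("neither" if they lie within 2 percentage points) (north / west / neither)
2. double product at the end, in percent of the substrate charged, north
3. double product at the end, in percent of the substrate charged, west

- the analysis behind the earlier runs scatters by 1 percentage point, standard deviation

The first chemist treats double product as the end of the line, so that north, charged with equal amounts of partner and substrate, stops when partner, its limiting reagent, is spent, and west, with partner to spare, ends at the charge minus whatever the capture agent has taken. The second accepts this for north but distrusts it for west, and treats any further addition as a correction to be sized by a measure of exposure: the surplus exposure, the partner charged beyond two per substrate, multiplied by the time of reading, which counts the partner-minutes that finished double product stands open to if it can take another partner. Dawn reached 81.0 M·s at its last reading and dusk −45.0 M·s, a negative figure, while north comes to −342 M·s and west to 408 M·s, which is 5.04 times dawn's, so the second chemist keeps the order of the two flasks but holds that the readings have not tested the end of the line at west's exposure and takes the first chemist's west figure as a ceiling, without a number to put beneath it.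

The forecast sides with the first chemist, naming west as the higher, with 22% for north and 75% for west, on the ground that “West has excess partner and finishes within 40 min”.

The mechanism behind the flasks:

    substrate + partner → single product (k = 0.0407 L mol⁻¹ s⁻¹, Ea = 56.0 kJ mol⁻¹)
    partner + single product → double product (k = 0.0163 L mol⁻¹ s⁻¹, Ea = 67.0 kJ mol⁻¹)
    partner + double product → tris adduct (k = 0.00123 L mol⁻¹ s⁻¹, Ea = 79.0 kJ mol⁻¹)
    single product + capture agent → trapped intermediate (k = 0.0254 L mol⁻¹ s⁻¹, Ea = 54.0 kJ mol⁻¹)
    (constants at 25 °C)

West does come out higher, but at 52.0%, with 31.1% standing as tris adduct at 40.0 min, whereas north gives 21.5% and holds 0.393% tris adduct, so the first view stands in north, where the surplus exposure is negative. West's tris adduct divided by its exposure of 408 M·s gives 7.63 × 10⁻⁴ L mol⁻¹ s⁻¹. The neighbouring flask, which is north with 0.14 M of substrate, has an exposure of 174 M·s, so that figure gives 13.3%, and that neighbouring flask holds 12.9% tris adduct at 10.0 min.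

(Readings and results are simulated for substances that don't exist; the scatter is artificial.)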